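The hydroperoxide at C1 next to the C10=C14 exocyclic methylene is read as the ene product of singlet oxygen and a C1=C10 alkene, so C1 can be a vinyl carbon until the last step. The ten-membered carbocycle (C1–C10) is then closed at C1–C2 by one-pot hydroboration and B-alkyl Suzuki–Miyaura macrocyclisation: the C2=C3 vinyl group becomes a C2 alkylborane that couples with an (E)-C1 vinyl iodide, which fixes the 1(10)E geometry. The precursor is a cis-disubstituted α-methylene-γ-butyrolactone (ring O–C6–C7–C11–C12) whose two cis arms carry the diene and the vinyl iodide; an indium Barbier coupling of two fragments assembles it.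

Key step: step 12

Remark: germacrane numbering is used throughout (ring C1–C10, lactone carbons C11–C13, C14, C15, side chain C1′–C4′). The target is taken as 1R,6S,7R,8S,3′R, that is 1β-OOH, cis-fused 12,6β-olide (H-6α, H-7α), 8α-acyloxy, with C3 and C6 cis across C4=C5 (4E by CIP because C15 carries oxygen). Compounds 1, 8, 11 and 22 are taken as commercial.

Step 1
Reactants: 1 (S)-2-{[(4-methoxybenzyl)oxy]methyl}oxirane
Product: 2 (S)-1-[(4-methoxybenzyl)oxy]pent-4-yn-2-ol
Conditions: LiC≡CH·H2NCH2CH2NH2, DMSO, rt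
Reagents that add atoms: lithium acetylide ethylenediamine complex, [Li+].[C-]#C.NCCN
Why: SN2 opening of the terminal epoxide at its CH2 carbon by the acetylide leaves the epoxide CH (the future C8) untouched.

Step 2
Reactants: 2 (S)-1-[(4-methoxybenzyl)oxy]pent-4-yn-2-ol
Product: 4 (2S,4E)-5-iodo-1-[(4-methoxybenzyl)oxy]-4-methylpent-4-en-2-ol, via vinylalane 3 (not isolated)
Conditions: AlMe3 (3 equiv), Cp2ZrCl2 (0.3 equiv), CH2Cl2, 0 °C to rt; then I2, THF, −30 °C
Reagents that add atoms: trimethylaluminium, C[Al](C)C; iodine, II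
Why: Negishi zirconium-catalysed syn-carboalumination puts methyl on the internal and aluminium on the terminal alkyne carbon, and iodinolysis with retention should give the (E)-vinyl iodide that later becomes C1=C10.

Step 3
Reactants: 4 (2S,4E)-5-iodo-1-[(4-methoxybenzyl)oxy]-4-methylpent-4-en-2-ol
Product: 5 tert-butyl{[(2S,4E)-5-iodo-1-[(4-methoxybenzyl)oxy]-4-methylpent-4-en-2-yl]oxy}dimethylsilane
Conditions: TBSCl, imidazole, DMF, rt
Reagents that add atoms: tert-butyldimethylsilyl chloride, CC(C)(C)[Si](C)(C)Cl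
Why: Standard silylation of the secondary alcohol, which later leaves the C6 hydroxyl as the only one able to lactonise.

Step 4
Reactants: 5 tert-butyl{[(2S,4E)-5-iodo-1-[(4-methoxybenzyl)oxy]-4-methylpent-4-en-2-yl]oxy}dimethylsilane
Product: 6 (2S,4E)-2-[(tert-butyldimethylsilyl)oxy]-5-iodo-4-methylpent-4-en-1-ol
Conditions: DDQ, CH2Cl2/pH 7 buffer, 0 °C to rt
Reagents that add atoms: none
Why: Oxidative cleavage of the electron-rich 4-methoxybenzyl ether by DDQ should leave the silyl ether and the vinyl iodide untouched.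

Step 5
Reactants: 6 (2S,4E)-2-[(tert-butyldimethylsilyl)oxy]-5-iodo-4-methylpent-4-en-1-ol
Product: 7 (2S,4E)-2-[(tert-butyldimethylsilyl)oxy]-5-iodo-4-methylpent-4-enal
Conditions: Dess–Martin periodinane, NaHCO3, CH2Cl2, 0 °C to rt
Reagents that add atoms: none
Why: Buffered Dess–Martin oxidation should give the α-silyloxy aldehyde without epimerisation at C8 or silyl migration.

Step 6
Reactants: 7 (2S,4E)-2-[(tert-butyldimethylsilyl)oxy]-5-iodo-4-methylpent-4-enal; 8 methyl acrylate
Product: 9 methyl (4S,6E)-4-[(tert-butyldimethylsilyl)oxy]-3-hydroxy-7-iodo-6-methyl-2-methylidenehept-6-enoate (C3 epimers)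
Conditions: DABCO (1 equiv), methyl acrylate (excess), MeOH (cat.), rt
Reagents that add atoms: none
Why: Morita–Baylis–Hillman reaction of the activated α-oxygenated aldehyde installs C11–C13 as the acrylate, and the new carbinol centre (C7) is erased in the next step.

Step 7
Reactants: 9 methyl (4S,6E)-4-[(tert-butyldimethylsilyl)oxy]-3-hydroxy-7-iodo-6-methyl-2-methylidenehept-6-enoate
Product: 10 methyl (2Z,4S,6E)-2-(bromomethyl)-4-[(tert-butyldimethylsilyl)oxy]-7-iodo-6-methylhepta-2,6-dienoate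
Conditions: NBS, Me2S, CH2Cl2, 0 °C to rt
Reagents that add atoms: N-bromosuccinimide, O=C1CCC(=O)N1Br
Why: Corey–Kim-type activation of the hydroxyl and SN2′ attack of bromide should give the favoured trisubstituted enoate with C8 cis to CH2Br, the geometry the Barbier step needs.

Step 8
Reactants: 11 4-[(tert-butyldimethylsilyl)oxy]but-2-yn-1-ol
Product: 13 (Z)-4-[(tert-butyldimethylsilyl)oxy]-3-iodobut-2-en-1-ol, via vinylalanate 12 (not isolated)
Conditions: NaAlH2(OCH2CH2OCH3)2, THF, 0 °C; then I2, THF, −78 °C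
Reagents that add atoms: iodine, II
Why: The aluminium alkoxide delivers hydride to the proximal alkyne carbon (trans-hydroalumination) to give a five-membered vinylalanate, and iodinolysis with retention places iodine cis to CH2OH.

Step 9
Reactants: 13 (Z)-4-[(tert-butyldimethylsilyl)oxy]-3-iodobut-2-en-1-ol
Product: 14 (E)-3-{[(tert-butyldimethylsilyl)oxy]methyl}penta-2,4-dien-1-ol
Conditions: Bu3SnCH=CH2, Pd(PPh3)4 (5 mol%), CuI (cat.), DMF, rt to 40 °C
Reagents that add atoms: tributyl(vinyl)stannane, C=C[Sn](CCCC)(CCCC)CCCC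
Why: Stille coupling with retention places the vinyl group (C2=C3) cis to the future C6 and C15 trans to it, as in the target.

Step 10
Reactants: 14 (E)-3-{[(tert-butyldimethylsilyl)oxy]methyl}penta-2,4-dien-1-ol
Product: 15 (E)-3-{[(tert-butyldimethylsilyl)oxy]methyl}penta-2,4-dienal
Conditions: Dess–Martin periodinane, NaHCO3, CH2Cl2, 0 °C; used at once
Reagents that add atoms: none
Why: Mild buffered Dess–Martin oxidation of the allylic alcohol should give the dienal without geometric isomerisation.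

Step 11
Reactants: 10 methyl (2Z,4S,6E)-2-(bromomethyl)-4-[(tert-butyldimethylsilyl)oxy]-7-iodo-6-methylhepta-2,6-dienoate; 15 (E)-3-{[(tert-butyldimethylsilyl)oxy]methyl}penta-2,4-dienal
Product: 17 (4S,5S)-4-[(1S,3E)-1-[(tert-butyldimethylsilyl)oxy]-4-iodo-3-methylbut-3-en-1-yl]-5-[(1E)-2-{[(tert-butyldimethylsilyl)oxy]methyl}buta-1,3-dien-1-yl]-3-methylideneoxolan-2-one (4,5-cis), via hydroxy ester 16 (not isolated)
Conditions: In powder, THF/H2O (1:1), rt; then PPTS (cat.), CH2Cl2, rt
Reagents that add atoms: none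
Why: Indium Barbier allylation through a closed chair transition state with C8 cis to CH2In should give the 6,7-syn adduct and hence the cis-lactone, the C8 stereocentre (H-8 eclipsing C7=C11 by allylic strain) sending the aldehyde to the face of C7 anti to the C8–O bond so that C6 and C7 are set as in the target, and mild acid then closes the γ-lactone on the only free hydroxyl.

Step 12
Reactants: 17 (4S,5S)-4-[(1S,3E)-1-[(tert-butyldimethylsilyl)oxy]-4-iodo-3-methylbut-3-en-1-yl]-5-[(1E)-2-{[(tert-butyldimethylsilyl)oxy]methyl}buta-1,3-dien-1-yl]-3-methylideneoxolan-2-one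
Product: 19 8α,15-bis[(tert-butyldimethylsilyl)oxy]germacra-1(10)E,4E,11(13)-trien-12,6β-olide, via B-alkyl-9-BBN borane 18 (not isolated)
Conditions: 9-BBN dimer, THF, 0 °C to rt; then slow addition to Pd(dppf)Cl2 (20 mol%), AsPh3, Cs2CO3, DMF/THF/H2O, rt, 0.002 M
Reagents that add atoms: none
Why: 9-BBN should add anti-Markovnikov to the terminal C2=C3 vinyl group of the diene to give the C2 alkylborane; zerovalent palladium then inserts into the C1–I bond, hydroxide-assisted transmetalation moves the C2 alkyl group from boron to palladium, and reductive elimination forms C1–C2. The closest known reaction type is the intramolecular B-alkyl Suzuki–Miyaura macrocyclisation of an ω-alkenyl vinyl iodide. The ten-membered carbocycle C1–C10 closes by reductive elimination from an eleven-membered alkyl(alkenyl)palladium ring, the C1=C10 bond becoming endocyclic. No stereocentre is created; the 1(10)E geometry is carried over from the vinyl iodide with retention and the C4=C5 geometry is not touched. The step needs hydroboration of the electron-rich monosubstituted vinyl group in preference to the electron-poor methylene lactone and the trisubstituted alkenes, and ring closure in preference to oligomerisation or Heck-type insertion into the methylene lactone; high dilution, room temperature, the bidentate phosphine and the cis-fused lactone, which holds both arms on one face, should secure this.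

Step 13
Reactants: 19 8α,15-bis[(tert-butyldimethylsilyl)oxy]germacra-1(10)E,4E,11(13)-trien-12,6β-olide
Product: 20 8α,15-dihydroxygermacra-1(10)E,4E,11(13)-trien-12,6β-olide
Conditions: HF·pyridine, pyridine, THF, 0 °C to rt
Reagents that add atoms: none
Why: Buffered fluoride should cleave both silyl ethers while the lactone and the diene survive.

Step 14
Reactants: 20 8α,15-dihydroxygermacra-1(10)E,4E,11(13)-trien-12,6β-olide
Product: 21 15-acetoxy-8α-hydroxygermacra-1(10)E,4E,11(13)-trien-12,6β-olide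
Conditions: AcCl (1.1 equiv), 2,4,6-collidine, CH2Cl2, −78 °C
Reagents that add atoms: acetyl chloride, CC(Cl)=O
Why: The unhindered primary allylic C15 hydroxyl should be acetylated far faster than the hindered secondary C8 hydroxyl at low temperature with a weak base.

Step 15
Reactants: 22 (R)-2-(2,2-dimethyl-1,3-dioxolan-4-yl)ethan-1-ol
Product: 23 (R)-2-(2,2-dimethyl-1,3-dioxolan-4-yl)acetaldehyde
Conditions: Dess–Martin periodinane, NaHCO3, CH2Cl2, 0 °C to rt
Reagents that add atoms: none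
Why: Buffered Dess–Martin oxidation should give the β-alkoxy aldehyde without β-elimination.

Step 16
Reactants: 23 (R)-2-(2,2-dimethyl-1,3-dioxolan-4-yl)acetaldehyde
Product: 24 (R)-2-(2,2-dimethyl-1,3-dioxolan-4-yl)prop-2-enal
Conditions: 37% aq. HCHO, pyrrolidine (10 mol%), propionic acid (10 mol%), i-PrOH, 45 °C
Reagents that add atoms: formaldehyde, C=O
Why: Amine-catalysed Mannich condensation with formaldehyde and elimination (organocatalytic α-methylenation) installs the exocyclic methylene without touching the dioxolane stereocentre.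

Step 17
Reactants: 24 (R)-2-(2,2-dimethyl-1,3-dioxolan-4-yl)prop-2-enal
Product: 25 (R)-2-(2,2-dimethyl-1,3-dioxolan-4-yl)prop-2-enoic acid
Conditions: NaClO2, NaH2PO4, 2-methylbut-2-ene, t-BuOH/H2O, 0 °C to rt
Reagents that add atoms: sodium chlorite, [Na+].[O-]Cl=O
Why: Pinnick oxidation converts the enal into the acid without affecting the 1,1-disubstituted alkene or the acetonide.

Step 18
Reactants: 21 15-acetoxy-8α-hydroxygermacra-1(10)E,4E,11(13)-trien-12,6β-olide; 25 (R)-2-(2,2-dimethyl-1,3-dioxolan-4-yl)prop-2-enoic acid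
Product: 27 15-acetoxy-8α-{[2-((4R)-2,2-dimethyl-1,3-dioxolan-4-yl)prop-2-enoyl]oxy}germacra-1(10)E,4E,11(13)-trien-12,6β-olide, via mixed anhydride 26 (not isolated)
Conditions: 2,4,6-trichlorobenzoyl chloride, Et3N, toluene, rt; then 21, DMAP, rt
Reagents that add atoms: none
Why: Yamaguchi esterification through the mixed anhydride should acylate the hindered C8 alcohol with retention of its configuration.

Step 19
Reactants: 27 15-acetoxy-8α-{[2-((4R)-2,2-dimethyl-1,3-dioxolan-4-yl)prop-2-enoyl]oxy}germacra-1(10)E,4E,11(13)-trien-12,6β-olide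
Product: 28 15-acetoxy-8α-{[(3R)-3,4-dihydroxy-2-methylidenebutanoyl]oxy}germacra-1(10)E,4E,11(13)-trien-12,6β-olide
Conditions: AcOH/H2O (4:1), rt
Reagents that add atoms: none
Why: Mild aqueous acid hydrolyses the acetonide while the allylic acetate, the esters and the acid-sensitive cyclodecadiene should survive at room temperature.

Step 20
Reactants: 28 15-acetoxy-8α-{[(3R)-3,4-dihydroxy-2-methylidenebutanoyl]oxy}germacra-1(10)E,4E,11(13)-trien-12,6β-olide
Product: 29 15-acetoxy-8α-{[(3R)-3,4-dihydroxy-2-methylidenebutanoyl]oxy}-1β-hydroperoxygermacra-4E,10(14),11(13)-trien-12,6β-olide (1R,6S,7R,8S; target)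
Conditions: O2, tetraphenylporphyrin (cat.), visible light, CH2Cl2, 0 °C, stopped at full conversion of 28
Reagents that add atoms: oxygen, O=O
Why: In this Schenck ene reaction singlet oxygen should attack only the electron-rich C1=C10 bond (C4=C5 is deactivated by two allylic oxygen substituents, the acrylate units are inert), bond to C1 from the outer face of the (E)-alkene in the conformer with C14 on the β-face and take hydrogen from the C14 methyl on the disubstituted side (cis effect), which sets 1β-OOH and the C10=C14 alkene.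

Compound list
1 | (S)-2-{[(4-methoxybenzyl)oxy]methyl}oxirane | COc1ccc(COC[C@@H]2CO2)cc1 | starting material
2 | (S)-1-[(4-methoxybenzyl)oxy]pent-4-yn-2-ol | COc1ccc(COC[C@@H](O)CC#C)cc1 | intermediate
3 | (E)-C1 dimethylvinylalane of 2 with O–AlMe2 at C8 | COc1ccc(COC[C@@H](O[Al](C)C)C/C(C)=C/[Al](C)C)cc1 | intermediate
4 | (2S,4E)-5-iodo-1-[(4-methoxybenzyl)oxy]-4-methylpent-4-en-2-ol | COc1ccc(COC[C@@H](O)C/C(C)=C/I)cc1 | intermediate
5 | tert-butyl{[(2S,4E)-5-iodo-1-[(4-methoxybenzyl)oxy]-4-methylpent-4-en-2-yl]oxy}dimethylsilane | COc1ccc(COC[C@@H](O[Si](C)(C)C(C)(C)C)C/C(C)=C/I)cc1 | intermediate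
6 | (2S,4E)-2-[(tert-butyldimethylsilyl)oxy]-5-iodo-4-methylpent-4-en-1-ol | OC[C@@H](O[Si](C)(C)C(C)(C)C)C/C(C)=C/I | intermediate
7 | (2S,4E)-2-[(tert-butyldimethylsilyl)oxy]-5-iodo-4-methylpent-4-enal | O=C[C@@H](O[Si](C)(C)C(C)(C)C)C/C(C)=C/I | intermediate
8 | methyl acrylate | C=CC(=O)OC | starting material
9 | methyl (4S,6E)-4-[(tert-butyldimethylsilyl)oxy]-3-hydroxy-7-iodo-6-methyl-2-methylidenehept-6-enoate (C3 epimers) | COC(=O)C(=C)C(O)[C@@H](O[Si](C)(C)C(C)(C)C)C/C(C)=C/I | intermediate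
10 | methyl (2Z,4S,6E)-2-(bromomethyl)-4-[(tert-butyldimethylsilyl)oxy]-7-iodo-6-methylhepta-2,6-dienoate | COC(=O)/C(CBr)=C/[C@@H](O[Si](C)(C)C(C)(C)C)C/C(C)=C/I | intermediate
11 | 4-[(tert-butyldimethylsilyl)oxy]but-2-yn-1-ol | CC(C)(C)[Si](C)(C)OCC#CCO | starting material
12 | sodium cyclic vinylalanate (five-membered O–Al–C3=C2–C1 ring, two 2-methoxyethoxy groups on Al) | CC(C)(C)[Si](C)(C)OCC1=CCO[Al-]1(OCCOC)OCCOC.[Na+] | intermediate
13 | (Z)-4-[(tert-butyldimethylsilyl)oxy]-3-iodobut-2-en-1-ol | CC(C)(C)[Si](C)(C)OC/C(I)=C/CO | intermediate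
14 | (E)-3-{[(tert-butyldimethylsilyl)oxy]methyl}penta-2,4-dien-1-ol | CC(C)(C)[Si](C)(C)OC/C(C=C)=C/CO | intermediate
15 | (E)-3-{[(tert-butyldimethylsilyl)oxy]methyl}penta-2,4-dienal | CC(C)(C)[Si](C)(C)OC/C(C=C)=C/C=O | intermediate
16 | methyl (3S,4S,5E)-3-[(1S,3E)-1-[(tert-butyldimethylsilyl)oxy]-4-iodo-3-methylbut-3-en-1-yl]-6-{[(tert-butyldimethylsilyl)oxy]methyl}-4-hydroxy-2-methylideneocta-5,7-dienoate (6,7-syn hydroxy ester) | COC(=O)C(=C)[C@@H]([C@@H](O)/C=C(/CO[Si](C)(C)C(C)(C)C)C=C)[C@@H](O[Si](C)(C)C(C)(C)C)C/C(C)=C/I | intermediate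
17 | (4S,5S)-4-[(1S,3E)-1-[(tert-butyldimethylsilyl)oxy]-4-iodo-3-methylbut-3-en-1-yl]-5-[(1E)-2-{[(tert-butyldimethylsilyl)oxy]methyl}buta-1,3-dien-1-yl]-3-methylideneoxolan-2-one (4,5-cis) | C=C1C(=O)O[C@@H](/C=C(/CO[Si](C)(C)C(C)(C)C)C=C)[C@H]1[C@@H](O[Si](C)(C)C(C)(C)C)C/C(C)=C/I | intermediate
18 | B-alkyl-9-BBN borane of 17 (boron on C2) | C=C1C(=O)O[C@@H](/C=C(/CO[Si](C)(C)C(C)(C)C)CCB2C3CCCC2CCC3)[C@H]1[C@@H](O[Si](C)(C)C(C)(C)C)C/C(C)=C/I | intermediate
19 | 8α,15-bis[(tert-butyldimethylsilyl)oxy]germacra-1(10)E,4E,11(13)-trien-12,6β-olide | C=C1C(=O)O[C@H]2/C=C(/CO[Si](C)(C)C(C)(C)C)CC/C=C(\C)C[C@H](O[Si](C)(C)C(C)(C)C)[C@@H]12 | intermediate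
20 | 8α,15-dihydroxygermacra-1(10)E,4E,11(13)-trien-12,6β-olide | C=C1C(=O)O[C@H]2/C=C(/CO)CC/C=C(\C)C[C@H](O)[C@@H]12 | intermediate
21 | 15-acetoxy-8α-hydroxygermacra-1(10)E,4E,11(13)-trien-12,6β-olide | C=C1C(=O)O[C@H]2/C=C(/COC(C)=O)CC/C=C(\C)C[C@H](O)[C@@H]12 | intermediate
22 | (R)-2-(2,2-dimethyl-1,3-dioxolan-4-yl)ethan-1-ol | OCC[C@@H]1COC(C)(C)O1 | starting material
23 | (R)-2-(2,2-dimethyl-1,3-dioxolan-4-yl)acetaldehyde | O=CC[C@@H]1COC(C)(C)O1 | intermediate
24 | (R)-2-(2,2-dimethyl-1,3-dioxolan-4-yl)prop-2-enal | C=C(C=O)[C@@H]1COC(C)(C)O1 | intermediate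
25 | (R)-2-(2,2-dimethyl-1,3-dioxolan-4-yl)prop-2-enoic acid | C=C(C(=O)O)[C@@H]1COC(C)(C)O1 | intermediate
26 | mixed anhydride of 25 and 2,4,6-trichlorobenzoic acid | C=C(C(=O)OC(=O)c1c(Cl)cc(Cl)cc1Cl)[C@@H]1COC(C)(C)O1 | intermediate
27 | 15-acetoxy-8α-{[2-((4R)-2,2-dimethyl-1,3-dioxolan-4-yl)prop-2-enoyl]oxy}germacra-1(10)E,4E,11(13)-trien-12,6β-olide | C=C1C(=O)O[C@H]2/C=C(/COC(C)=O)CC/C=C(\C)C[C@H](OC(=O)C(=C)[C@@H]3COC(C)(C)O3)[C@@H]12 | intermediate
28 | 15-acetoxy-8α-{[(3R)-3,4-dihydroxy-2-methylidenebutanoyl]oxy}germacra-1(10)E,4E,11(13)-trien-12,6β-olide | C=C1C(=O)O[C@H]2/C=C(/COC(C)=O)CC/C=C(\C)C[C@H](OC(=O)C(=C)[C@@H](O)CO)[C@@H]12 | intermediate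
29 | 15-acetoxy-8α-{[(3R)-3,4-dihydroxy-2-methylidenebutanoyl]oxy}-1β-hydroperoxygermacra-4E,10(14),11(13)-trien-12,6β-olide (1R,6S,7R,8S) | C=C1C(=O)O[C@H]2/C=C(/COC(C)=O)CC[C@@H](OO)C(=C)C[C@H](OC(=O)C(=C)[C@@H](O)CO)[C@@H]12 | target

Total step count: 20. Longest linear sequence: 14 steps (steps 1–7, 11–14, 18–20).

Steps most likely to fail

Step 12. The exocyclic acrylate unit of the lactone may be consumed (conjugate reduction by the borane, insertion into the vinylpalladium intermediate), or intermolecular coupling may outrun closure of the strained ring. The fallback sets out from 17 and comes back at 19, and closes the ring on a substrate that no longer holds the acceptor alkene. Dimethylamine in THF should add to C13 to give the β-(dimethylamino)methyl lactone F1. Hydroboration as before gives the borane F2, and the same palladium-catalysed closure the amine-masked macrocycle F3. Methyl iodide then gives the trimethylammonium iodide F4, and aqueous NaHCO3 (Hofmann-type elimination) should restore the methylene lactone of 19.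

Step 20. Oxygen may be delivered to C1 from the wrong face of C1=C10 if the conformer with C14 on the α-face reacts, and hydrogen abstraction from C2 may compete. The fallback sets out from 27 and comes back at 29, and sets C1 by an SN2 inversion instead of by conformation. Photooxygenation of 27 is run to give the 1α-hydroperoxide F5, which PPh3 reduces to the 1α-allylic alcohol F6. MsCl/Et3N at −78 °C gives the 1α-mesylate F7, and anhydrous H2O2 in Et2O displaces it in situ with inversion to the 1β-hydroperoxide acetonide F8. AcOH/H2O then gives 29.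

Step 11. The allylindium may show poor facial selectivity with respect to the C8 stereocentre, and the dienal may drift in geometry, which would give the lactone epimeric at C6 and C7. The fallback sets out from 9 and comes back at 16, and replaces indium by a boron-centred chair under catalyst control. Ac2O/DMAP converts 9 into the allylic acetate F9. Copper-catalysed SN2′ borylation (B2pin2, CuCl, LiCl, KOAc, DMF) gives the allylboronate F10 with C8 cis to CH2B. Its addition to 15 under a chiral BINOL-derived phosphoric acid (the enantiomer matched to the 6S carbinol) should give the pinacol borate F11 and, after hydrolytic work-up, 16.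

Further compounds
F1 | step 12 | β-(dimethylamino)methyl lactone from 17 (C11 epimers) | CN(C)CC1C(=O)O[C@@H](/C=C(/CO[Si](C)(C)C(C)(C)C)C=C)[C@H]1[C@@H](O[Si](C)(C)C(C)(C)C)C/C(C)=C/I
F2 | step 12 | B-alkyl-9-BBN borane of F1 | CN(C)CC1C(=O)O[C@@H](/C=C(/CO[Si](C)(C)C(C)(C)C)CCB2C3CCCC2CCC3)[C@H]1[C@@H](O[Si](C)(C)C(C)(C)C)C/C(C)=C/I
F3 | step 12 | 13-(dimethylamino)-11,13-dihydro derivative of 19 (amine-masked macrocycle) | CN(C)CC1C(=O)O[C@H]2/C=C(/CO[Si](C)(C)C(C)(C)C)CC/C=C(\C)C[C@H](O[Si](C)(C)C(C)(C)C)[C@@H]12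
F4 | step 12 | trimethylammonium iodide of F3 | C[N+](C)(C)CC1C(=O)O[C@H]2/C=C(/CO[Si](C)(C)C(C)(C)C)CC/C=C(\C)C[C@H](O[Si](C)(C)C(C)(C)C)[C@@H]12.[I-]
F5 | step 20 | 1α-hydroperoxy-10(14)-ene from 27 (C1 epimer, acetonide) | C=C1C(=O)O[C@H]2/C=C(/COC(C)=O)CC[C@H](OO)C(=C)C[C@H](OC(=O)C(=C)[C@@H]3COC(C)(C)O3)[C@@H]12
F6 | step 20 | 1α-hydroxy-10(14)-ene acetonide | C=C1C(=O)O[C@H]2/C=C(/COC(C)=O)CC[C@H](O)C(=C)C[C@H](OC(=O)C(=C)[C@@H]3COC(C)(C)O3)[C@@H]12
F7 | step 20 | 1α-methanesulfonate of F6 | C=C1C(=O)O[C@H]2/C=C(/COC(C)=O)CC[C@H](OS(C)(=O)=O)C(=C)C[C@H](OC(=O)C(=C)[C@@H]3COC(C)(C)O3)[C@@H]12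
F8 | step 20 | 1β-hydroperoxy-10(14)-ene acetonide (acetonide of 29) | C=C1C(=O)O[C@H]2/C=C(/COC(C)=O)CC[C@@H](OO)C(=C)C[C@H](OC(=O)C(=C)[C@@H]3COC(C)(C)O3)[C@@H]12
F9 | step 11 | acetate of 9 | COC(=O)C(=C)C(OC(C)=O)[C@@H](O[Si](C)(C)C(C)(C)C)C/C(C)=C/I
F10 | step 11 | methyl (2E,4S,6E)-4-[(tert-butyldimethylsilyl)oxy]-7-iodo-6-methyl-2-[(pinacolboryl)methyl]hepta-2,6-dienoate | COC(=O)/C(CB1OC(C)(C)C(C)(C)O1)=C/[C@@H](O[Si](C)(C)C(C)(C)C)C/C(C)=C/I
F11 | step 11 | pinacol borate ester of 16 | COC(=O)C(=C)[C@@H]([C@@H](OB1OC(C)(C)C(C)(C)O1)/C=C(/CO[Si](C)(C)C(C)(C)C)C=C)[C@@H](O[Si](C)(C)C(C)(C)C)C/C(C)=C/I
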